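**Retrosynthetic overview**
- The target is the acetate of a cis-3-hydroxy-γ-cyclogeranyl umbelliferyl ether. The ring CH–CMe2 bond is cut back to (R)-6',7'-epoxyauraptene and closed by a light-driven Cp2TiCl2/Co(dmgH)2(py)Cl radical cycloisomerisation.
- The (R)-epoxide comes from the (S)-6',7'-diol by mesylation and closure with inversion; the aryl ether C–O bond comes from umbelliferone and a (2E,6S)-triol by Mitsunobu reaction.
- The (E)-trisubstituted alkene comes from a terminal alkyne by Cp2ZrCl2-catalysed carboalumination and formaldehyde trapping.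
- The alkyne diol comes from ethyl (S)-5-oxooxolane-2-carboxylate (L-glutamic acid series) by double MeMgBr addition and lactol homologation. This is the only purchased stereocenter; it becomes the carbinol carbon and controls the second center in the ring closure.
- Ring order: coumarin bicycle bought intact, oxirane in step 5, cyclohexane last in step 6.

Assumption: ethyl (2S)-5-oxooxolane-2-carboxylate and umbelliferone are bought as such.

**Route**

Step 1
Reactants: 1 ethyl (2S)-5-oxooxolane-2-carboxylate
Product: 2 (5S)-5-(2-hydroxypropan-2-yl)oxolan-2-one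
Conditions: MeMgBr (2.1 equiv), THF, −78 → −40 °C
Reagents that add atoms: methylmagnesium bromide, C[Mg]Br
Why: Grignard addition to an ester: the α-alkoxy ester is markedly more electrophilic than the lactone carbonyl and takes up both equivalents of MeMgBr at low temperature, and the purchased (S) center is not touched.

Step 2
Reactants: 2 (5S)-5-(2-hydroxypropan-2-yl)oxolan-2-one
Product: 4 (3S)-2-methylhept-6-yne-2,3-diol, via lactol 3 (not isolated)
Conditions: i-Bu2AlH (2.2 equiv), CH2Cl2, −78 °C; then MeOH, K2CO3, MeC(O)C(N2)P(O)(OMe)2, −78 °C → rt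
Reagents that add atoms: dimethyl (1-diazo-2-oxopropyl)phosphonate (Ohira–Bestmann reagent), CC(=O)C(=[N+]=[N-])P(=O)(OC)OC
Why: Partial lactone reduction to the lactol, then Ohira–Bestmann (Seyferth–Gilbert) homologation of its open hydroxy-aldehyde form gives the terminal alkyne under K2CO3/MeOH, which cannot epimerise the carbinol center.

Step 3
Reactants: 4 (3S)-2-methylhept-6-yne-2,3-diol
Product: 6 (2E,6S)-3,7-dimethyloct-2-ene-1,6,7-triol, via alkenylalane 5 (not isolated)
Conditions: AlMe3 (5 equiv), Cp2ZrCl2 (0.25 equiv), CH2Cl2, 0 °C → rt; then (CH2O)n (excess), 0 °C → rt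
Reagents that add atoms: trimethylaluminium, C[Al](C)C; formaldehyde (as paraformaldehyde), C=O
Why: Negishi Cp2ZrCl2-catalysed carboalumination adds Me and Al syn across the terminal alkyne with Me on the internal carbon (the two hydroxyls ride as aluminium alkoxides), and the alkenyl–Al bond is hydroxymethylated with retention, so only the E alkene forms.

Step 4
Reactants: 6 (2E,6S)-3,7-dimethyloct-2-ene-1,6,7-triol, 7 umbelliferone (7-hydroxy-2H-chromen-2-one)
Product: 8 7-{[(2E,6S)-6,7-dihydroxy-3,7-dimethyloct-2-en-1-yl]oxy}-2H-chromen-2-one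
Conditions: PPh3, DIAD, THF, 0 °C → rt
Reagents that add atoms: none
Why: Mitsunobu etherification: the acidic phenol (pKa about 7.8) displaces the oxyphosphonium of the unhindered primary allylic alcohol by SN2, the secondary and tertiary hydroxyls being too hindered to compete; alkene geometry and the stereocenter are untouched.

Step 5
Reactants: 8 7-{[(2E,6S)-6,7-dihydroxy-3,7-dimethyloct-2-en-1-yl]oxy}-2H-chromen-2-one
Product: 10 7-({(2E)-5-[(2R)-3,3-dimethyloxiran-2-yl]-3-methylpent-2-en-1-yl}oxy)-2H-chromen-2-one, via mesylate 9 (not isolated)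
Conditions: MsCl (1.1 equiv), Et3N, CH2Cl2, −20 °C; then K2CO3, MeOH, 0 °C → rt
Reagents that add atoms: none
Why: Selective mesylation of the secondary hydroxyl (the tertiary one is inert) and intramolecular Williamson closure by the tertiary alkoxide go with clean inversion at the carbinol carbon, turning the (S)-diol into the (R)-epoxide.

Step 6
Reactants: 10 7-({(2E)-5-[(2R)-3,3-dimethyloxiran-2-yl]-3-methylpent-2-en-1-yl}oxy)-2H-chromen-2-one
Product: 12 7-{[(1S,3R)-3-acetoxy-2,2-dimethyl-6-methylidenecyclohexyl]methoxy}-2H-chromen-2-one, via cyclised alcohol 11 (not isolated)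
Conditions: Cp2TiCl2 (10 mol %), Co(dmgH)2(py)Cl (2 mol %), 2,4,6-collidine·HCl (20 mol %), i-Pr2NEt (10 mol %), degassed THF (0.02 M), 525 nm LEDs, 25 °C; then Ac2O, Et3N, DMAP (cat.), rt
Reagents that add atoms: acetic anhydride, CC(=O)OC(C)=O
Why: Proposed new method: green light excites Cp2TiCl2, which is reductively quenched (initiation by the amine) to Cp2TiCl; this trivalent titanium species opens the epoxide at the tertiary carbon (Nugent–RajanBabu regiochemistry, the C–O bond at the stereocenter stays intact), the β-titanoxy tertiary radical closes 6-endo onto the (E)-alkene through a chair with the titanoxy and aryloxymethyl groups both equatorial, which sets the new (S) center cis to the (R) carbinol, the divalent cobaloxime then takes a hydrogen atom from the least hindered β-position (the methyl) to give the exocyclic alkene, and the cobalt hydride returns a proton (via collidinium) and an electron to the tetravalent titanium alkoxide so that both catalysts turn over without a stoichiometric reductant while light re-cleaves any Co–C resting state; the closest known reaction types are the Cp2TiCl-mediated radical cyclisation of epoxypolyprenes and the titanium/cobalt radical redox-relay isomerisation of epoxides, and the crude alcohol is then acetylated by standard DMAP-catalysed acylation.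

**Compound list**

1 | ethyl (2S)-5-oxooxolane-2-carboxylate | CCOC(=O)[C@@H]1CCC(=O)O1 | starting material
2 | (5S)-5-(2-hydroxypropan-2-yl)oxolan-2-one | CC(C)(O)[C@@H]1CCC(=O)O1 | intermediate
3 | (5S)-5-(2-hydroxypropan-2-yl)oxolan-2-ol (lactol, anomer mixture) | CC(C)(O)[C@@H]1CCC(O)O1 | intermediate
4 | (3S)-2-methylhept-6-yne-2,3-diol | CC(C)(O)[C@@H](O)CCC#C | intermediate
5 | [(1E,5S)-5,6-bis(dimethylalumanyloxy)-2,6-dimethylhept-1-en-1-yl]dimethylalumane | C[Al](C)OC(C)(C)[C@@H](O[Al](C)C)CC/C(C)=C/[Al](C)C | intermediate
6 | (2E,6S)-3,7-dimethyloct-2-ene-1,6,7-triol | CC(C)(O)[C@@H](O)CC/C(C)=C/CO | intermediate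
7 | umbelliferone (7-hydroxy-2H-chromen-2-one) | O=c1ccc2ccc(O)cc2o1 | starting material
8 | 7-{[(2E,6S)-6,7-dihydroxy-3,7-dimethyloct-2-en-1-yl]oxy}-2H-chromen-2-one | CC(C)(O)[C@@H](O)CC/C(C)=C/COc1ccc2ccc(=O)oc2c1 | intermediate
9 | (3S,6E)-2-hydroxy-2,6-dimethyl-8-[(2-oxo-2H-chromen-7-yl)oxy]oct-6-en-3-yl methanesulfonate | CC(C)(O)[C@@H](OS(C)(=O)=O)CC/C(C)=C/COc1ccc2ccc(=O)oc2c1 | intermediate
10 | 7-({(2E)-5-[(2R)-3,3-dimethyloxiran-2-yl]-3-methylpent-2-en-1-yl}oxy)-2H-chromen-2-one | CC1(C)O[C@@H]1CC/C(C)=C/COc1ccc2ccc(=O)oc2c1 | intermediate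
11 | 7-{[(1S,3R)-3-hydroxy-2,2-dimethyl-6-methylidenecyclohexyl]methoxy}-2H-chromen-2-one (hydroxyl and aryloxymethyl cis) | C=C1CC[C@@H](O)C(C)(C)[C@H]1COc1ccc2ccc(=O)oc2c1 | intermediate
12 | 7-{[(1S,3R)-3-acetoxy-2,2-dimethyl-6-methylidenecyclohexyl]methoxy}-2H-chromen-2-one (acetoxy and aryloxymethyl cis) | C=C1CC[C@@H](OC(C)=O)C(C)(C)[C@H]1COc1ccc2ccc(=O)oc2c1 | target

**Step count and risks**

Total step count: 6. Longest linear sequence: 6 steps (1 → 12); umbelliferone 7 enters in step 4.

Three steps most likely to fail:

The first risk is step 6, the untested dual catalysis. The cobaloxime may take a hydrogen atom from the acyclic tertiary radical before it cyclises, which would give the acyclic allylic alcohol. Endocyclic alkene isomers may form, or turnover may stall. The fallback sets out from epoxide 10 and uses the known thermal chemistry. Cp2TiCl2 (0.2 equiv), manganese powder, Me3SiCl and 2,4,6-collidine in THF at rt generate Cp2TiCl, which brings about the same chair-controlled radical cyclisation and exocyclic alkene formation. This gives 7-({(1S,3R)-2,2-dimethyl-6-methylidene-3-[(trimethylsilyl)oxy]cyclohexyl}methoxy)-2H-chromen-2-one F1 in which the hydroxyl is silylated. Dilute HCl in THF at 0 °C then frees alcohol 11 from F1 and the route is rejoined there; acetylation with Ac2O, Et3N and DMAP gives 12.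

The second risk is step 3, where the unprotected 1,2-diol may tie up zirconium and aluminium and stall the carboalumination, or the hydroxymethylation of the alkenylalane may be slow. The fallback sets out from alkyne 4 and builds the E alkene by a hydroalumination–iodination–cuprate sequence instead. n-BuLi (3.1 equiv) and (CH2O)n in THF give (6S)-7-methyloct-2-yne-1,6,7-triol F2 by hydroxymethylation of the lithium acetylide. LiAlH4/NaOMe in THF followed by I2 turns F2 into (2Z,6S)-3-iodo-7-methyloct-2-ene-1,6,7-triol F3 by hydroxyl-directed trans-hydroalumination. Me2CuLi (excess) then replaces the iodine of F3 by methyl with retention and comes back to the route at triol 6.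

The third risk is step 2, the one-pot lactone-to-alkyne conversion; the lactol may react sluggishly with the diazophosphonate anion in the presence of aluminium salts. The fallback sets out from lactone 2. It is reduced with i-Bu2AlH and lactol 3 is isolated after work-up with aq. potassium sodium tartrate. Wittig reaction with Ph3P=CHCl (from (chloromethyl)triphenylphosphonium chloride and NaN(SiMe3)2, THF) gives (3S)-7-chloro-2-methylhept-6-ene-2,3-diol F4 as an E/Z mixture. Dehydrochlorination of F4 with n-BuLi (4 equiv, THF, −78 → 0 °C) comes back to the route at alkyne 4.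

**Further compounds**

F1 | step 6 | 7-({(1S,3R)-2,2-dimethyl-6-methylidene-3-[(trimethylsilyl)oxy]cyclohexyl}methoxy)-2H-chromen-2-one | C=C1CC[C@@H](O[Si](C)(C)C)C(C)(C)[C@H]1COc1ccc2ccc(=O)oc2c1
F2 | step 3 | (6S)-7-methyloct-2-yne-1,6,7-triol | CC(C)(O)[C@@H](O)CCC#CCO
F3 | step 3 | (2Z,6S)-3-iodo-7-methyloct-2-ene-1,6,7-triol | CC(C)(O)[C@@H](O)CC/C(I)=C/CO
F4 | step 2 | (3S)-7-chloro-2-methylhept-6-ene-2,3-diol | CC(C)(O)[C@@H](O)CCC=CCl
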